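**Plan**
- **Cuts:** The four phenols are masked as benzyl ethers. Ring C is traced back from the pyranone through the flavanone and the flavan-4-ol to a 2-aryl-2H-chromene. That ring is opened at C4–C4a to give an aryl 1-arylpropargyl ether. The ether is cut at O1–C2 into a ring A phenol and a ring B propargylic alcohol, and the alcohol is cut at C2–C3 into an aldehyde and an acetylide.
- **Enabling feature:** Ring A is fully substituted. Of the two carbons flanking C8a (the carbon that bears O1), only C4a carries hydrogen in the phenol. C8 and the para carbon C6 both carry OMe, so a sigmatropic shift starting at O1 can end irreversibly at one carbon only.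
- **Forward order:** Rings A and B are bought as arenes. Ring A gains two oxygens by way of a symmetrical dibromide, and ring B is formylated and ethynylated. The halves are joined at O1–C2. Ring C, the only ring built, arises in the thermal cascade, is then oxygenated at C4 and dehydrogenated, and the benzyl groups are removed last.
- **Stereochemistry:** The target has no stereocentre. The propargylic carbon, C2 and C4 are transient racemic or epimeric centres that are all gone after step 13, so nothing has to be controlled.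

Key step: step 10

**Step 1**
Reactants: 1 2,6-dimethoxyphenol
Product: 2 2-(benzyloxy)-1,3-dimethoxybenzene
Conditions: BnBr, K2CO3, DMF, 60 °C
Reagents that add atoms: benzyl bromide, BrCc1ccccc1
Why: Williamson etherification of the phenoxide with a benzylic bromide masks the future O7 with a group that hydrogenolysis removes at the end.

**Step 2**
Reactants: 2 2-(benzyloxy)-1,3-dimethoxybenzene
Product: 3 3-(benzyloxy)-1,5-dibromo-2,4-dimethoxybenzene
Conditions: NBS (2.1 equiv), MeCN, 0 °C → rt, dark
Reagents that add atoms: N-bromosuccinimide, O=C1CCC(=O)N1Br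
Why: In this electrophilic aromatic bromination the two outer ring CH positions are each ortho to one methoxy group and para to the other, while the middle CH is activated only by the twisted central benzyloxy group, so two equivalents should give the symmetrical dibromide.

**Step 3**
Reactants: 3 3-(benzyloxy)-1,5-dibromo-2,4-dimethoxybenzene
Product: 6 3-(benzyloxy)-5-bromo-2,4-dimethoxyphenol, via aryllithium 4 (not isolated), via dimethyl arylboronate 5 (not isolated)
Conditions: n-BuLi (1.0 equiv), THF, −78 °C; B(OMe)3, −78 °C → rt; AcOH, 30% aq H2O2, 0 °C → rt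
Reagents that add atoms: hydrogen peroxide, OO
Why: Bromine–lithium exchange, borylation and oxidative 1,2-aryl migration turn C–Br into C–OH, and because the two bromines are equivalent, one equivalent of n-BuLi breaks the symmetry without any regiochemical question.

**Step 4**
Reactants: 6 3-(benzyloxy)-5-bromo-2,4-dimethoxyphenol
Product: 7 1,3-bis(benzyloxy)-5-bromo-2,4-dimethoxybenzene
Conditions: BnBr, K2CO3, DMF, 60 °C
Reagents that add atoms: benzyl bromide, BrCc1ccccc1
Why: Williamson etherification fixes the new oxygen as the future 5-O-benzyl group while the remaining bromine marks the site of the future O1.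

**Step 5**
Reactants: 7 1,3-bis(benzyloxy)-5-bromo-2,4-dimethoxybenzene
Product: 10 3,5-bis(benzyloxy)-2,4-dimethoxyphenol, via aryllithium 8 (not isolated), via dimethyl arylboronate 9 (not isolated)
Conditions: n-BuLi (1.05 equiv), THF, −78 °C; B(OMe)3, −78 °C → rt; AcOH, 30% aq H2O2, 0 °C → rt
Reagents that add atoms: hydrogen peroxide, OO
Why: The same bromine–lithium exchange, borylation and boronate oxidation places the free hydroxyl between a CH and a C–OMe, and exchange at −78 °C is much faster than deprotonation of the benzyl ethers.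

**Step 6**
Reactants: 11 2-methoxyhydroquinone
Product: 12 1,4-bis(benzyloxy)-2-methoxybenzene
Conditions: BnBr (2.2 equiv), K2CO3, DMF, 60 °C, N2
Reagents that add atoms: benzyl bromide, BrCc1ccccc1
Why: Double Williamson etherification under nitrogen protects both hydroquinone oxygens before air can oxidise the dianion.

**Step 7**
Reactants: 12 1,4-bis(benzyloxy)-2-methoxybenzene
Product: 14 2,5-bis(benzyloxy)-4-methoxybenzaldehyde, via aryl iminium salt 13 (not isolated)
Conditions: POCl3, DMF, 0 → 70 °C; then ice-water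
Reagents that add atoms: N,N-dimethylformamide, CN(C)C=O; water, O
Why: Vilsmeier–Haack formylation of a 1,2,4-trialkoxybenzene attacks the carbon para to the methoxy group and ortho to a benzyloxy group, which is the only unhindered position activated by two donors.

**Step 8**
Reactants: 14 2,5-bis(benzyloxy)-4-methoxybenzaldehyde; 15 ethynylmagnesium bromide
Product: 16 1-[2,5-bis(benzyloxy)-4-methoxyphenyl]prop-2-yn-1-ol (racemic)
Conditions: THF, 0 °C → rt; then aq NH4Cl
Reagents that add atoms: none
Why: Grignard 1,2-addition of the acetylide to the aldehyde forms the C2–C3 bond, and the new carbinol centre is racemic because no chiral element is present or needed.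

**Step 9**
Reactants: 10 3,5-bis(benzyloxy)-2,4-dimethoxyphenol; 16 1-[2,5-bis(benzyloxy)-4-methoxyphenyl]prop-2-yn-1-ol (racemic)
Product: 17 1,3-bis(benzyloxy)-5-({1-[2,5-bis(benzyloxy)-4-methoxyphenyl]prop-2-yn-1-yl}oxy)-2,4-dimethoxybenzene (racemic)
Conditions: PPh3, DIAD (added last, slowly), toluene, 0 °C → rt
Reagents that add atoms: none
Why: In this Mitsunobu etherification the oxyphosphonium salt of the secondary propargylic alcohol is displaced at carbon by the phenoxide oxygen of 10, and the non-polar solvent and low temperature keep the ion pair tight so that O-alkylation should prevail.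

**Step 10**
Reactants: 17 1,3-bis(benzyloxy)-5-({1-[2,5-bis(benzyloxy)-4-methoxyphenyl]prop-2-yn-1-yl}oxy)-2,4-dimethoxybenzene (racemic)
Product: 21 5,7-bis(benzyloxy)-2-[2,5-bis(benzyloxy)-4-methoxyphenyl]-6,8-dimethoxy-2H-chromene (racemic), via allenyl dienone 18 (not isolated), via allenylphenol 19 (not isolated), via o-quinone methide 20 (not isolated)
Conditions: N,N-diethylaniline (degassed), 150 °C, Ar, base-washed glass
Reagents that add atoms: none
Why: This is an aromatic propargyl Claisen cascade in which a concerted [3,3] shift bonds the alkyne terminus (future C4) to C4a as the O1–CH(aryl) bond breaks, the allenyl dienone 18 enolises to allenylphenol 19, a 1,5-hydrogen shift from the hydroxyl to the central allene carbon gives the Z-configured o-quinone methide 20, and 20 cyclises. The closest known reaction type is the thermal rearrangement of aryl 1-arylprop-2-ynyl ethers to 2-aryl-2H-chromenes (flav-3-enes) in high-boiling amine solvents. Ring C, the one ring formed, closes by a thermally allowed disrotatory six-electron oxa-electrocyclisation of the O1=C8a–C4a=C4–C3=C2 oxatriene, which restores the O1–C2 bond and the aromaticity of ring A. C2 is the only new stereocentre, nothing in the substrate controls it, it should be obtained racemic, and it disappears in step 13. Regioselectivity between the two ortho carbons is secured by substitution, because a shift to C8 (or onward to C6) gives a methoxy-blocked dienone that cannot enolise and can only revert, whereas the shift to C4a is made irreversible by tautomerisation. Chemoselectivity is needed against heterolysis to a propargylic cation stabilised by ring B, and it is favoured by the basic, weakly polar solvent, the base-washed glass and the moderate temperature that the donor aryl group on the breaking C–O bond allows.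

**Step 11**
Reactants: 21 5,7-bis(benzyloxy)-2-[2,5-bis(benzyloxy)-4-methoxyphenyl]-6,8-dimethoxy-2H-chromene (racemic)
Product: 22 5,7-bis(benzyloxy)-2-[2,5-bis(benzyloxy)-4-methoxyphenyl]-6,8-dimethoxy-3,4-dihydro-2H-chromen-4-ol (racemic, mixture of C4 epimers)
Conditions: Mn(dpm)3 (cat., dpm = 2,2,6,6-tetramethylheptane-3,5-dionate), PhSiH3, O2 (1 atm), i-PrOH–CH2Cl2, 0 °C → rt
Reagents that add atoms: dioxygen, O=O
Why: In this Mukaiyama hydration a metal hydride delivers a hydrogen atom to C3 because that gives the benzylic C4 radical stabilised by ring A, O2 traps this radical and the silane reduces the peroxide to the alcohol, the C4 configuration is irrelevant, and any ketone formed by over-oxidation is simply the next product.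

**Step 12**
Reactants: 22 5,7-bis(benzyloxy)-2-[2,5-bis(benzyloxy)-4-methoxyphenyl]-6,8-dimethoxy-3,4-dihydro-2H-chromen-4-ol
Product: 23 5,7-bis(benzyloxy)-2-[2,5-bis(benzyloxy)-4-methoxyphenyl]-6,8-dimethoxy-2,3-dihydro-4H-chromen-4-one (racemic flavanone)
Conditions: n-Pr4N[RuO4] (TPAP, cat.), NMO, 4 Å MS, CH2Cl2, rt
Reagents that add atoms: none
Why: Ley–Griffith oxidation converts the secondary benzylic alcohol into the ketone in an acid-free medium, which avoids ionisation of the very electron-rich flavan-4-ol.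

**Step 13**
Reactants: 23 5,7-bis(benzyloxy)-2-[2,5-bis(benzyloxy)-4-methoxyphenyl]-6,8-dimethoxy-2,3-dihydro-4H-chromen-4-one
Product: 25 5,7-bis(benzyloxy)-2-[2,5-bis(benzyloxy)-4-methoxyphenyl]-6,8-dimethoxy-4H-chromen-4-one, via 3-iodoflavanone 24 (not isolated)
Conditions: I2 (10 mol %), DMSO, 120 °C
Reagents that add atoms: none
Why: In this iodine-catalysed flavanone dehydrogenation the enol is iodinated at C3, loss of HI gives the aromatic pyranone and erases C2, DMSO re-oxidises HI to I2, and the small iodine charge limits iodination of ring B.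

**Step 14**
Reactants: 25 5,7-bis(benzyloxy)-2-[2,5-bis(benzyloxy)-4-methoxyphenyl]-6,8-dimethoxy-4H-chromen-4-one
Product: 26 5,7-dihydroxy-2-(2,5-dihydroxy-4-methoxyphenyl)-6,8-dimethoxy-4H-chromen-4-one (CNP0297724.0)
Conditions: H2 (1 atm), 10% Pd/C, THF–MeOH, rt; filtration under Ar
Reagents that add atoms: none
Why: Catalytic hydrogenolysis cleaves all four aryl benzyl ethers at once, the methyl ethers and the C2=C3 bond of the aromatic pyranone should be inert at one atmosphere and room temperature, and exclusion of air protects the hydroquinone-type ring B.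

**Compound list**
1 | 2,6-dimethoxyphenol | COc1cccc(OC)c1O | starting material
2 | 2-(benzyloxy)-1,3-dimethoxybenzene | COc1cccc(OC)c1OCc1ccccc1 | intermediate
3 | 3-(benzyloxy)-1,5-dibromo-2,4-dimethoxybenzene | COc1c(Br)cc(Br)c(OC)c1OCc1ccccc1 | intermediate
4 | [3-(benzyloxy)-5-bromo-2,4-dimethoxyphenyl]lithium | COc1c([Li])cc(Br)c(OC)c1OCc1ccccc1 | intermediate
5 | dimethyl [3-(benzyloxy)-5-bromo-2,4-dimethoxyphenyl]boronate | COB(OC)c1cc(Br)c(OC)c(OCc2ccccc2)c1OC | intermediate
6 | 3-(benzyloxy)-5-bromo-2,4-dimethoxyphenol | COc1c(O)cc(Br)c(OC)c1OCc1ccccc1 | intermediate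
7 | 1,3-bis(benzyloxy)-5-bromo-2,4-dimethoxybenzene | COc1c(OCc2ccccc2)cc(Br)c(OC)c1OCc1ccccc1 | intermediate
8 | [3,5-bis(benzyloxy)-2,4-dimethoxyphenyl]lithium | COc1c([Li])cc(OCc2ccccc2)c(OC)c1OCc1ccccc1 | intermediate
9 | dimethyl [3,5-bis(benzyloxy)-2,4-dimethoxyphenyl]boronate | COB(OC)c1cc(OCc2ccccc2)c(OC)c(OCc2ccccc2)c1OC | intermediate
10 | 3,5-bis(benzyloxy)-2,4-dimethoxyphenol | COc1c(O)cc(OCc2ccccc2)c(OC)c1OCc1ccccc1 | intermediate
11 | 2-methoxyhydroquinone (2-methoxybenzene-1,4-diol) | COc1cc(O)ccc1O | starting material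
12 | 1,4-bis(benzyloxy)-2-methoxybenzene | COc1cc(OCc2ccccc2)ccc1OCc1ccccc1 | intermediate
13 | N-{[2,5-bis(benzyloxy)-4-methoxyphenyl]methylidene}-N-methylmethanaminium dichlorophosphate | COc1cc(OCc2ccccc2)c(C=[N+](C)C)cc1OCc1ccccc1.[O-]P(Cl)(Cl)=O | intermediate
14 | 2,5-bis(benzyloxy)-4-methoxybenzaldehyde | COc1cc(OCc2ccccc2)c(C=O)cc1OCc1ccccc1 | intermediate
15 | ethynylmagnesium bromide | C#C[Mg]Br | starting material
16 | 1-[2,5-bis(benzyloxy)-4-methoxyphenyl]prop-2-yn-1-ol (racemic) | C#CC(O)c1cc(OCc2ccccc2)c(OC)cc1OCc1ccccc1 | intermediate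
17 | 1,3-bis(benzyloxy)-5-({1-[2,5-bis(benzyloxy)-4-methoxyphenyl]prop-2-yn-1-yl}oxy)-2,4-dimethoxybenzene (racemic) | C#CC(Oc1cc(OCc2ccccc2)c(OC)c(OCc2ccccc2)c1OC)c1cc(OCc2ccccc2)c(OC)cc1OCc1ccccc1 | intermediate
18 | 3,5-bis(benzyloxy)-6-{3-[2,5-bis(benzyloxy)-4-methoxyphenyl]propa-1,2-dien-1-yl}-2,4-dimethoxycyclohexa-2,4-dien-1-one (mixture of stereoisomers) | O=C1C(OC)=C(OCc2ccccc2)C(OC)=C(OCc2ccccc2)C1C=C=Cc1cc(OCc2ccccc2)c(OC)cc1OCc1ccccc1 | intermediate
19 | 3,5-bis(benzyloxy)-2-{3-[2,5-bis(benzyloxy)-4-methoxyphenyl]propa-1,2-dien-1-yl}-4,6-dimethoxyphenol (racemic allene) | COc1c(O)c(C=C=Cc2cc(OCc3ccccc3)c(OC)cc2OCc2ccccc2)c(OCc2ccccc2)c(OC)c1OCc1ccccc1 | intermediate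
20 | (6Z)-3,5-bis(benzyloxy)-6-{3-[2,5-bis(benzyloxy)-4-methoxyphenyl]prop-2-en-1-ylidene}-2,4-dimethoxycyclohexa-2,4-dien-1-one (side-chain C=C geometry not defined) | O=C1C(OC)=C(OCc2ccccc2)C(OC)=C(OCc2ccccc2)/C1=C/C=Cc1cc(OCc2ccccc2)c(OC)cc1OCc1ccccc1 | intermediate
21 | 5,7-bis(benzyloxy)-2-[2,5-bis(benzyloxy)-4-methoxyphenyl]-6,8-dimethoxy-2H-chromene (racemic) | COc1cc(OCc2ccccc2)c(cc1OCc1ccccc1)C1C=Cc2c(OCc3ccccc3)c(OC)c(OCc3ccccc3)c(OC)c2O1 | intermediate
22 | 5,7-bis(benzyloxy)-2-[2,5-bis(benzyloxy)-4-methoxyphenyl]-6,8-dimethoxy-3,4-dihydro-2H-chromen-4-ol (racemic, C4 epimers) | COc1cc(OCc2ccccc2)c(cc1OCc1ccccc1)C1CC(O)c2c(OCc3ccccc3)c(OC)c(OCc3ccccc3)c(OC)c2O1 | intermediate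
23 | 5,7-bis(benzyloxy)-2-[2,5-bis(benzyloxy)-4-methoxyphenyl]-6,8-dimethoxy-2,3-dihydro-4H-chromen-4-one (racemic) | COc1cc(OCc2ccccc2)c(cc1OCc1ccccc1)C1CC(=O)c2c(OCc3ccccc3)c(OC)c(OCc3ccccc3)c(OC)c2O1 | intermediate
24 | 5,7-bis(benzyloxy)-2-[2,5-bis(benzyloxy)-4-methoxyphenyl]-3-iodo-6,8-dimethoxy-2,3-dihydro-4H-chromen-4-one (racemic, C3 epimers) | COc1cc(OCc2ccccc2)c(cc1OCc1ccccc1)C1C(I)C(=O)c2c(OCc3ccccc3)c(OC)c(OCc3ccccc3)c(OC)c2O1 | intermediate
25 | 5,7-bis(benzyloxy)-2-[2,5-bis(benzyloxy)-4-methoxyphenyl]-6,8-dimethoxy-4H-chromen-4-one | COc1cc(OCc2ccccc2)c(cc1OCc1ccccc1)-c1cc(=O)c2c(OCc3ccccc3)c(OC)c(OCc3ccccc3)c(OC)c2o1 | intermediate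
26 | 5,7-dihydroxy-2-(2,5-dihydroxy-4-methoxyphenyl)-6,8-dimethoxy-4H-chromen-4-one (CNP0297724.0) | COc1cc(O)c(-c2cc(=O)c3c(O)c(OC)c(O)c(OC)c3o2)cc1O | target

**Total step count:** 14.
**Longest linear sequence:** 11 (steps 1–5 and 9–14). The ring B branch (steps 6–8) joins at step 9.

**Steps most likely to fail**

**Step 10.**
- **Risk:** The doubly activated benzylic and propargylic C–O bond may break heterolytically before the sigmatropic shift takes place, and recombination at carbon would then misplace the aryl group. The 2H-chromene may also disproportionate at the reaction temperature if traces of acid are present.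
- **Fallback:** This fallback gives up the pericyclic closure and builds ring C by carbonylation. It sets out from 10 and 14 and comes back at 25.
  - Phenol 10 is iodinated at its only ring CH (NIS, MeCN, 0 °C) to give 3,5-bis(benzyloxy)-2-iodo-4,6-dimethoxyphenol F1.
  - Aldehyde 14 is homologated with the Ohira–Bestmann reagent (K2CO3, MeOH) to give 1,4-bis(benzyloxy)-2-ethynyl-5-methoxybenzene F2.
  - A carbonylative Sonogashira coupling of F1 and F2 (PdCl2(PPh3)2 cat., CO 1 atm, Et2NH, heat) brings in C4 as carbon monoxide. It gives 1-[4,6-bis(benzyloxy)-2-hydroxy-3,5-dimethoxyphenyl]-3-[2,5-bis(benzyloxy)-4-methoxyphenyl]prop-2-yn-1-one F3 in the flask.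
  - The amine then promotes 6-endo conjugate addition of the phenol of F3 to the ynone, which gives flavone 25 directly.

**Step 9.**
- **Risk:** The oxyphosphonium salt of the very electron-rich benzylic, propargylic alcohol may ionise. That would lead to C-alkylation of the phenol at its free carbon, SN2' capture or elimination in place of O-alkylation.
- **Fallback:** This fallback replaces phosphonium activation by a metal-bound electrophile. It sets out from 16 and comes back at 17.
  - Alcohol 16 is acetylated (Ac2O, Et3N, DMAP, CH2Cl2, 0 °C) to give 1-[2,5-bis(benzyloxy)-4-methoxyphenyl]prop-2-yn-1-yl acetate F4.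
  - F4 is coupled with phenol 10 by copper-catalysed propargylic substitution (Cu(MeCN)4PF6 cat., i-Pr2NEt, MeCN, 0 °C).
  - The terminal alkyne forms a copper allenylidene, which the phenoxide oxygen attacks at the propargylic carbon under basic conditions to give ether 17.

**Step 11.**
- **Risk:** The benzylic radical may be reduced faster than it is oxygenated, which amounts to net hydrogenation of C3=C4. Autoxidation at the doubly activated C2–H and slow hydrogen atom transfer next to the 5-benzyloxy group are further risks.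
- **Fallback:** This fallback uses ionic chemistry and carries a leaving group at C3, so no separate dehydrogenation is needed. It sets out from 21 and comes back at 25.
  - Halohydrin formation (NBS, aqueous DMSO, 0 °C) opens the bromonium ion with water at benzylic C4. This gives 5,7-bis(benzyloxy)-2-[2,5-bis(benzyloxy)-4-methoxyphenyl]-3-bromo-6,8-dimethoxy-3,4-dihydro-2H-chromen-4-ol F5.
  - Oxidation with Dess–Martin periodinane (NaHCO3, CH2Cl2) gives 5,7-bis(benzyloxy)-2-[2,5-bis(benzyloxy)-4-methoxyphenyl]-3-bromo-6,8-dimethoxy-2,3-dihydro-4H-chromen-4-one F6.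
  - Dehydrobromination (DBU, CH2Cl2, rt) gives flavone 25.

**Further compounds**
F1 | step 10 | 3,5-bis(benzyloxy)-2-iodo-4,6-dimethoxyphenol | COc1c(O)c(I)c(OCc2ccccc2)c(OC)c1OCc1ccccc1
F2 | step 10 | 1,4-bis(benzyloxy)-2-ethynyl-5-methoxybenzene | C#Cc1cc(OCc2ccccc2)c(OC)cc1OCc1ccccc1
F3 | step 10 | 1-[4,6-bis(benzyloxy)-2-hydroxy-3,5-dimethoxyphenyl]-3-[2,5-bis(benzyloxy)-4-methoxyphenyl]prop-2-yn-1-one | COc1cc(OCc2ccccc2)c(C#CC(=O)c2c(O)c(OC)c(OCc3ccccc3)c(OC)c2OCc2ccccc2)cc1OCc1ccccc1
F4 | step 9 | 1-[2,5-bis(benzyloxy)-4-methoxyphenyl]prop-2-yn-1-yl acetate (racemic) | C#CC(OC(C)=O)c1cc(OCc2ccccc2)c(OC)cc1OCc1ccccc1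
F5 | step 11 | 5,7-bis(benzyloxy)-2-[2,5-bis(benzyloxy)-4-methoxyphenyl]-3-bromo-6,8-dimethoxy-3,4-dihydro-2H-chromen-4-ol (racemic, diastereomer mixture) | COc1cc(OCc2ccccc2)c(cc1OCc1ccccc1)C1C(Br)C(O)c2c(OCc3ccccc3)c(OC)c(OCc3ccccc3)c(OC)c2O1
F6 | step 11 | 5,7-bis(benzyloxy)-2-[2,5-bis(benzyloxy)-4-methoxyphenyl]-3-bromo-6,8-dimethoxy-2,3-dihydro-4H-chromen-4-one (racemic, diastereomer mixture) | COc1cc(OCc2ccccc2)c(cc1OCc1ccccc1)C1C(Br)C(=O)c2c(OCc3ccccc3)c(OC)c(OCc3ccccc3)c(OC)c2O1
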